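## Retrosynthetic overview

1. Leoligin is cut at the ester (Mitsunobu reaction with angelic acid) to the primary alcohol. This goes back through reduction and C3 epimerisation to a 2,3-cis-3,4-trans 2-aryl-4-benzyltetrahydrofuran-3-carbaldehyde.
2. Enabling feature: in the tetrahydrofuran ring (O1, C2 to C5) the chain O1–C2(aryl)–C3–CH2–O is a masked aldol. C2 is an ether carbon with an electron-rich aryl group (latent oxocarbenium carbon), and C3 bears an oxygenated one-carbon branch (latent aldehyde enolate carbon). A bond from the branch oxygen to C2 therefore stores both partners in one seven-membered cyclic vinyl acetal.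
3. Key disconnection C2–C3: the tetrahydrofuran comes from a 2-aryl-5-benzyl-4,5-dihydro-1,3-dioxepine by a Lewis acid [1,3] O-to-C ring contraction (seven to five). This makes the C–C bond, two stereocentres and the formyl handle at once, under control of the lone stereocentre C5.
4. The dihydrodioxepine comes from an enantioselective Heck benzylation (3,4-dimethoxybenzyl trifluoroacetate) of the achiral 4,7-dihydro-1,3-dioxepine made from cis-butenediol and veratraldehyde.
5. Ring order: seven-membered acetal ring (step 1), then the tetrahydrofuran ring (step 4). Both arenes are bought.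

Key step: step 4

Remark on numbering: dioxepines are numbered O1, C2, O3, C4 to C7 and tetrahydrofurans O1, C2 to C5. C5 of 6 becomes C4 of 8.

The route is written for the ligand enantiomer that delivers 5R in step 3.

## Route

Step 1
Reactants: 1 (Z)-but-2-ene-1,4-diol; 2 3,4-dimethoxybenzaldehyde
Product: 3 2-(3,4-dimethoxyphenyl)-4,7-dihydro-1,3-dioxepine
Conditions: p-TsOH·H2O (cat.), toluene, reflux, Dean–Stark trap
Reagents that add atoms: none
Why: Acid-catalysed acetalisation with azeotropic removal of water, in which the cis geometry of the diol lets the seven-membered ring close and the product keeps a mirror plane through C2, so that no stereocentre has to be controlled.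

Step 2
Reactants: 4 (3,4-dimethoxyphenyl)methanol
Product: 5 3,4-dimethoxybenzyl trifluoroacetate
Conditions: (CF3CO)2O, pyridine, Et2O, 0 °C; used without storage
Reagents that add atoms: trifluoroacetic anhydride, O=C(OC(=O)C(F)(F)F)C(F)(F)F
Why: O-acylation of a primary benzylic alcohol with an anhydride turns the hydroxyl group into a leaving group that zerovalent palladium can ionise, and no stereocentre is formed.

Step 3
Reactants: 3 2-(3,4-dimethoxyphenyl)-4,7-dihydro-1,3-dioxepine; 5 3,4-dimethoxybenzyl trifluoroacetate
Product: 6 (5R)-5-(3,4-dimethoxybenzyl)-2-(3,4-dimethoxyphenyl)-4,5-dihydro-1,3-dioxepine (C2 epimers carried on together)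
Conditions: Pd(dba)2 (5 mol %), BINOL-derived N,N-bis(1-phenylethyl)phosphoramidite (12 mol %; diastereomer with both phenylethyl centres unlike the axis, enantiomer giving the 5R product), Li2CO3, 3 in excess (3 equiv), THF, 60 °C
Reagents that add atoms: none
Why: Enantioselective Mizoroki–Heck benzylation of a cyclic olefin, in which oxidative addition to zerovalent palladium gives a cationic benzylpalladium complex, the chiral phosphoramidite selects one of the two enantiotopic olefin carbons for syn carbopalladation and thereby sets C5 as R on either ring face, and syn β-hydride elimination can only run toward C7 because the C5–H bond is anti to palladium, which delivers the enol ether.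

Step 4
Reactants: 6 (5R)-5-(3,4-dimethoxybenzyl)-2-(3,4-dimethoxyphenyl)-4,5-dihydro-1,3-dioxepine
Product: 8 (2S,3R,4R)-4-(3,4-dimethoxybenzyl)-2-(3,4-dimethoxyphenyl)tetrahydrofuran-3-carbaldehyde (2,3-cis-3,4-trans), via oxocarbenium triflate 7 (not isolated)
Conditions: TBSOTf (0.2 equiv), CH2Cl2, −78 °C; then Et3N, −78 °C
Reagents that add atoms: none
Why: TBSOTf silylates the enol ether oxygen O1 of either C2 epimer of 6, the C2–O1 bond ionises with the push of O3 and of the 3,4-dimethoxyphenyl group, and the open ion 7, an (E)-aryl oxocarbenium ion tethered to a (Z)-silyl enol ether, recloses by C–C bond formation between C6 and C2 and hands the silyl group on to the next molecule of 6, so that O1 and C7 leave the seven-membered ring as the formyl group and O3, C2, C6, C5 and C4 remain as the tetrahydrofuran. The closest known reaction type is the Lewis acid mediated [1,3] O-to-C rearrangement of cyclic vinyl acetals (Petasis–Ferrier type ring contraction of 4,5-dihydro-1,3-dioxepines to tetrahydrofuran-3-carbaldehydes), in essence an intramolecular Mukaiyama aldol addition to an oxocarbenium ion. The one ring that closes does so in a 5-(enolexo)-endo-trig mode, endo with respect to the C=O+ bond, which is accepted for such cationic acceptors because the early, loose transition state needs little orbital alignment. C3 is controlled by the C5 stereocentre of 6 through 1,3-allylic strain: next to the (Z)-enol ether the C5–H bond takes the inside position, the CH2–O tether reaches over one face and the benzyl group points outward, so that formyl and benzyl end up trans. C2 is set under kinetic control, since silyl triflates at −78 °C steer this closure through a compact synclinal transition state to the 2,3-cis product, which here also puts the pseudoequatorial aryl group on the ring face opposite to the benzyl group, the 2,4-trans relationship that the target needs. The step needs cleavage of C2–O1 and not C2–O3 (only O1 leaves as an enolate equivalent, and cleavage at O3 is reversible and leads nowhere), attack by the enol carbon and not by the dimethoxybenzyl ring (five- against seven-membered closure, stronger nucleophile) and no equilibration of the product (catalytic Lewis acid, −78 °C, amine quench).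

Step 5
Reactants: 8 (2S,3R,4R)-4-(3,4-dimethoxybenzyl)-2-(3,4-dimethoxyphenyl)tetrahydrofuran-3-carbaldehyde
Product: 10 [(2S,3R,4R)-4-(3,4-dimethoxybenzyl)-2-(3,4-dimethoxyphenyl)tetrahydrofuran-3-yl]methanol, via 2,3-trans-3,4-cis aldehyde 9 (not isolated)
Conditions: DBU (0.3 equiv), CH2Cl2, 23 °C; then MeOH, NaBH4, 0 °C; purification at the alcohol stage
Reagents that add atoms: none
Why: Base-mediated epimerisation of an α-stereogenic aldehyde through its enolate followed by borohydride reduction, in which C2 and C4 stay fixed and trans to each other, so that the formyl group must be cis to one neighbour and should settle trans to the ring-bound, branched aryl group at C2 (3S in 9 and, by a change of substituent priorities only, 3R in 10), while β-elimination of the ring oxygen is held back because the C2–O1 bond lies in the nodal plane of the exocyclic enolate (the reverse of a 5-endo-trig closure).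

Step 6
Reactants: 10 [(2S,3R,4R)-4-(3,4-dimethoxybenzyl)-2-(3,4-dimethoxyphenyl)tetrahydrofuran-3-yl]methanol; 11 angelic acid, (Z)-2-methylbut-2-enoic acid
Product: 12 leoligin
Conditions: PPh3, DIAD, THF, 0 °C to 23 °C
Reagents that add atoms: none
Why: The Mitsunobu esterification activates the primary alcohol and not the acid, so that the angelate attacks as a carboxylate and its Z double bond cannot drift to the tiglate through an activated acyl species, and no ring stereocentre is touched because the substitution takes place at the CH2 group.

## Compound list

1 | (Z)-but-2-ene-1,4-diol | OC/C=C\CO | starting material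
2 | 3,4-dimethoxybenzaldehyde (veratraldehyde) | COc1ccc(C=O)cc1OC | starting material
3 | 2-(3,4-dimethoxyphenyl)-4,7-dihydro-1,3-dioxepine | COc1ccc(C2OCC=CCO2)cc1OC | intermediate
4 | (3,4-dimethoxyphenyl)methanol (veratryl alcohol) | COc1ccc(CO)cc1OC | starting material
5 | 3,4-dimethoxybenzyl trifluoroacetate | COc1ccc(COC(=O)C(F)(F)F)cc1OC | intermediate
6 | (5R)-5-(3,4-dimethoxybenzyl)-2-(3,4-dimethoxyphenyl)-4,5-dihydro-1,3-dioxepine, both C2 epimers (C2 left open) | O1C=C[C@@H](Cc2ccc(OC)c(OC)c2)COC1c1ccc(OC)c(OC)c1 | intermediate
7 | open ion pair: (E)-aryl oxocarbenium ion tethered to the (Z)-tert-butyldimethylsilyl enol ether, triflate counterion | COc1ccc(C=[O+]C[C@H](Cc2ccc(OC)c(OC)c2)/C=C\O[Si](C)(C)C(C)(C)C)cc1OC.[O-]S(=O)(=O)C(F)(F)F | intermediate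
8 | (2S,3R,4R)-4-(3,4-dimethoxybenzyl)-2-(3,4-dimethoxyphenyl)tetrahydrofuran-3-carbaldehyde (2,3-cis-3,4-trans) | O=C[C@@H]1[C@@H](Cc2ccc(OC)c(OC)c2)CO[C@@H]1c1ccc(OC)c(OC)c1 | intermediate
9 | (2S,3S,4R)-4-(3,4-dimethoxybenzyl)-2-(3,4-dimethoxyphenyl)tetrahydrofuran-3-carbaldehyde (2,3-trans-3,4-cis) | O=C[C@H]1[C@@H](Cc2ccc(OC)c(OC)c2)CO[C@@H]1c1ccc(OC)c(OC)c1 | intermediate
10 | [(2S,3R,4R)-4-(3,4-dimethoxybenzyl)-2-(3,4-dimethoxyphenyl)tetrahydrofuran-3-yl]methanol | OC[C@H]1[C@@H](Cc2ccc(OC)c(OC)c2)CO[C@@H]1c1ccc(OC)c(OC)c1 | intermediate
11 | angelic acid, (Z)-2-methylbut-2-enoic acid | C/C=C(/C)C(=O)O | starting material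
12 | leoligin | C/C=C(/C)C(=O)OC[C@H]1[C@@H](Cc2ccc(OC)c(OC)c2)CO[C@@H]1c1ccc(OC)c(OC)c1 | target

## Step count and risks

Total step count: 6. Longest linear sequence: 5 (steps 1, 3, 4, 5, 6).

**Step 3.**
- **What may go wrong:** carbopalladation of the unstrained 1,2-disubstituted olefin by the benzylpalladium species may be slow. The benzyl unit may then homocouple, and the two enantiotopic olefin carbons may be told apart only weakly.
- **Fallback (sets out from 4, takes in 2, returns at 6):** the stereocentre is made by an enantioselective 1,3-hydrogen shift instead of by C–C bond formation. PBr3 in Et2O at 0 °C turns 4 into 4-(bromomethyl)-1,2-dimethoxybenzene F1. Syn hydrostannylation of commercial but-2-yne-1,4-diol (Bu3SnH, PdCl2(PPh3)2 cat., THF) gives (E)-2-(tributylstannyl)but-2-ene-1,4-diol F2, in which both CH2OH groups are cis. Stille coupling of the two (Pd2(dba)3, AsPh3, CuI, DMF) gives (Z)-2-(3,4-dimethoxybenzyl)but-2-ene-1,4-diol F3. Acetalisation with 2 as in step 1 gives racemic 5-(3,4-dimethoxybenzyl)-2-(3,4-dimethoxyphenyl)-4,7-dihydro-1,3-dioxepine F4. A chiral nickel hydride made from NiBr2((R,R)-Me-DuPHOS) and LiBHEt3 in THF at low temperature then moves the double bond from C5=C6 to C6=C7. Hydrogen goes to one face of C5 in both C2 enantiomers, which should give 6.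

**Step 4.**
- **What may go wrong:** the acetal configuration may not be fully lost before the C–C bond forms, or the closure may become reversible because the aryl group stabilises the cation. Either process erodes the kinetic 2,3-cis selectivity and thus the 2,4-trans relationship. The electron-rich benzyl ring may also capture a cationic centre.
- **Fallback (sets out from 6, returns at 8):** C2 is fixed by chirality transfer from the acetal carbon instead of by a transition-state preference in a free ion. The C2 epimers of 6 are separated on silica gel deactivated with Et3N. Only the 2,5-trans epimer, (2S,5R)-5-(3,4-dimethoxybenzyl)-2-(3,4-dimethoxyphenyl)-4,5-dihydro-1,3-dioxepine F5, is rearranged, now with Me2AlCl in toluene–hexane at −78 °C. In this unpolar medium the aluminium enolate and the oxocarbenium ion should stay a contact ion pair and recombine on the face from which O1 left (stereoretentive [1,3] O-to-C shift). Retention at C2 maps the 2,5-trans relationship onto the 2,4-trans relationship, and 1,3-allylic strain sets C3 as before, which should give 8.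

**Step 5.**
- **What may go wrong:** the equilibrium may not lie far enough on the 2,3-trans-3,4-cis side, or the ring may open slowly by β-elimination on long exposure to base.
- **Fallback (sets out from 8, returns at 9):** C3 is set by kinetic protonation instead of by equilibration. TBSOTf and Et3N in CH2Cl2 convert 8 into its exocyclic tert-butyldimethylsilyl enol ether F6 (C3=CH–OTBS, C2 and C4 unchanged). The enolate is released at −78 °C with TBAF in the presence of 2,6-di-tert-butyl-4-methylphenol as a bulky proton source. Protonation from the less hindered face gives the contra-thermodynamic epimer. If the equilibrium of step 5 favours 8, the same steric bias should make 9 the kinetic product, which is reduced at once with NaBH4 as in step 5.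

## Further compounds

F1 | step 3 | 4-(bromomethyl)-1,2-dimethoxybenzene | COc1ccc(CBr)cc1OC
F2 | step 3 | (E)-2-(tributylstannyl)but-2-ene-1,4-diol | OC/C=C(\CO)[Sn](CCCC)(CCCC)CCCC
F3 | step 3 | (Z)-2-(3,4-dimethoxybenzyl)but-2-ene-1,4-diol | OC/C=C(\CO)Cc1ccc(OC)c(OC)c1
F4 | step 3 | 5-(3,4-dimethoxybenzyl)-2-(3,4-dimethoxyphenyl)-4,7-dihydro-1,3-dioxepine (racemic) | COc1ccc(CC2=CCOC(OC2)c2ccc(OC)c(OC)c2)cc1OC
F5 | step 4 | (2S,5R)-5-(3,4-dimethoxybenzyl)-2-(3,4-dimethoxyphenyl)-4,5-dihydro-1,3-dioxepine (2,5-trans epimer of 6) | O1C=C[C@@H](Cc2ccc(OC)c(OC)c2)CO[C@@H]1c1ccc(OC)c(OC)c1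
F6 | step 5 | exocyclic tert-butyldimethylsilyl enol ether of 8 (enol ether geometry open) | CC(C)(C)[Si](C)(C)OC=C1[C@@H](Cc2ccc(OC)c(OC)c2)CO[C@@H]1c1ccc(OC)c(OC)c1
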